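**Plan**

- Cuts, in retrosynthetic order: the two O–CH3 bonds; ring C at O1–C2, C2–C3 and the C4–C4a acyl bond; N–CH3; the N1–C2 bond of the piperidine with excision of N1, so that piperidine C6 becomes the oxime carbon of a cyclopentanone; last the aryl–cyclopentane C–C bond.
- Forward order: ring A (1,3,5-trimethoxybenzene) and a five-membered carbocycle (cyclopentanone) are joined first; the carbocycle is enlarged to the piperidine by nitrogen insertion; N-methylation follows; the pyranone ring C is built on the arene; O-demethylation ends the route.
- Enabling feature: piperidine C2 is a benzylic CH bonded to both N1 and flavone C8. Without N1, C2–C3–C4–C5–C6 is a 2-arylcyclopentane in which C6 can be an oxime carbon. In the (E)-oxime the aryl-bearing carbon lies anti to the N–O bond and is the better migrating group, so a reductive Beckmann shift inserts N between C6 and C2 and delivers the secondary amine at once.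
- Stereochemistry: the only stereocentre is set as C2 of a trans-2-arylcyclopentanol by reagent-controlled asymmetric hydroboration (IpcBH2) of the arylcyclopentene. It is kept through ketone and oxime and passed to the C–N bond with retention in the ring expansion (R throughout).

Key step: step 5

Remark: CIP analysis of the target gives the R configuration at C2 of the piperidine (N > aryl C > CH2 > H); all intermediates are drawn to match.

**Step 1**
Reactants: 1 1,3,5-trimethoxybenzene; 2 cyclopentanone
Product: 5 2-(cyclopent-1-en-1-yl)-1,3,5-trimethoxybenzene, via (2,4,6-trimethoxyphenyl)lithium 3 (not isolated), via 1-(2,4,6-trimethoxyphenyl)cyclopentan-1-ol 4 (not isolated)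
Conditions: n-BuLi, THF, 0 °C → rt; then 2, −78 °C → rt; H2O quench; then TsOH·H2O (cat.), toluene, 40 °C
Reagents that add atoms: none
Why: Directed ortho-lithiation between two methoxy groups gives aryllithium 3, its 1,2-addition to the ketone gives the tertiary benzylic alcohol 4, and acid-catalysed E1 dehydration of this very ionisable alcohol should give the aryl alkene 5; no stereocentre is formed.

**Step 2**
Reactants: 5 2-(cyclopent-1-en-1-yl)-1,3,5-trimethoxybenzene
Product: 7 (1S,2R)-2-(2,4,6-trimethoxyphenyl)cyclopentan-1-ol, via isopinocampheyl[trans-2-(2,4,6-trimethoxyphenyl)cyclopentyl]borane 6 (not isolated)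
Conditions: IpcBH2 prepared from (+)-α-pinene, Et2O, −25 °C; then NaOH, H2O2, 0 °C → rt
Reagents that add atoms: hydrogen peroxide, OO
Why: Brown asymmetric hydroboration–oxidation: syn anti-Markovnikov addition puts boron on the unsubstituted alkene carbon and hydrogen on the aryl-bearing carbon from the same face, the isopinocampheyl group selects the face (sense taken by analogy with 1-arylcycloalkenes, the antipodal reagent being available if the sense is reversed), and oxidation with retention should give the trans alcohol with both stereocentres set by reagent control.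

**Step 3**
Reactants: 7 (1S,2R)-2-(2,4,6-trimethoxyphenyl)cyclopentan-1-ol
Product: 8 (2R)-2-(2,4,6-trimethoxyphenyl)cyclopentan-1-one
Conditions: Dess–Martin periodinane, pyridine, CH2Cl2, 0 °C → rt
Reagents that add atoms: none
Why: Dess–Martin oxidation under buffered, non-enolising conditions removes the carbinol stereocentre while C2 should hold, because the enol gains little conjugation from the twisted di-ortho-substituted aryl ring.

**Step 4**
Reactants: 8 (2R)-2-(2,4,6-trimethoxyphenyl)cyclopentan-1-one
Product: 9 (1E,2R)-2-(2,4,6-trimethoxyphenyl)cyclopentan-1-one oxime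
Conditions: NH2OH·HCl, NaOAc, EtOH–H2O, rt
Reagents that add atoms: hydroxylamine hydrochloride, NO.Cl
Why: Oxime condensation at acetate-buffered pH; the hydroxyl should settle anti to the bulky C2 substituent (E isomer), which presets the migrating group, and the oxime is less prone to α-epimerisation than the ketone.

**Step 5**
Reactants: 9 (1E,2R)-2-(2,4,6-trimethoxyphenyl)cyclopentan-1-one oxime
Product: 11 (2R)-2-(2,4,6-trimethoxyphenyl)piperidine, via (2R)-2-(2,4,6-trimethoxyphenyl)-2,3,4,5-tetrahydropyridine 10 (not isolated)
Conditions: DIBAL-H (5 equiv), CH2Cl2, −78 → 0 °C; aq. Rochelle salt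
Reagents that add atoms: none
Why: DIBAL-H first forms the O-aluminated oximate (H2 evolution), a second Lewis-acidic aluminium centre ionises the N–O bond while the anti-periplanar C1–C2 σ-bond shifts from carbon to nitrogen in a concerted suprafacial 1,2-migration, and the resulting N-alkyl nitrilium is reduced by Al–H to the cyclic aldimine 10 and then to the amine. The closest known reaction type is the organoaluminium-promoted Beckmann rearrangement–reduction of ketoximes, that is the DIBAL-H reductive ring expansion of cycloalkanone oximes to azacycloalkanes. No ring is closed from a chain: the five-membered carbocycle is enlarged to the six-membered N1–C2–C3–C4–C5–C6 ring by insertion of nitrogen between C1 and C2 of the oxime. No new stereocentre arises; C2 migrates with its bonding electron pair and keeps H, aryl and C3 in place, so the R configuration is transferred to the new C–N bond with retention. The step needs C2 and not C5 to migrate, which the E geometry of 9 secures because only the group anti to oxygen migrates; it also needs migration to outrun heterolytic C1–C2 fragmentation and direct C=N reduction, which the non-polar solvent, low temperature and excess hydride are chosen to favour.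

**Step 6**
Reactants: 11 (2R)-2-(2,4,6-trimethoxyphenyl)piperidine
Product: 13 (2R)-1-methyl-2-(2,4,6-trimethoxyphenyl)piperidine, via (2R)-1-methylidene-2-(2,4,6-trimethoxyphenyl)piperidin-1-ium 12 (not isolated)
Conditions: aq. HCHO, NaBH(OAc)3, ClCH2CH2Cl, rt
Reagents that add atoms: formaldehyde, C=O
Why: Reductive amination of the secondary amine through iminium 12 with a mild acyloxyborohydride at room temperature should methylate nitrogen without touching the benzylic C–N stereocentre.

**Step 7**
Reactants: 13 (2R)-1-methyl-2-(2,4,6-trimethoxyphenyl)piperidine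
Product: 15 1-[2-hydroxy-4,6-dimethoxy-3-[(2R)-1-methylpiperidin-2-yl]phenyl]ethan-1-one, via 1-[2,4,6-trimethoxy-3-[(2R)-1-methylpiperidin-2-yl]phenyl]ethan-1-one 14 (not isolated)
Conditions: Ac2O, BF3·OEt2, CH2Cl2, 0 °C → rt; aq. Na2CO3
Reagents that add atoms: acetic anhydride, CC(=O)OC(C)=O
Why: Friedel–Crafts acetylation at the only kind of free, doubly methoxy-activated ring position gives 14, and BF3 chelated between the new carbonyl and the ortho methoxy group that is twisted out of plane by the neighbouring piperidinyl group should cleave that O–CH3 bond selectively (known behaviour of 2,4,6-trimethoxyphenyl-substituted piperidines), giving the phenol that becomes O1 next to C8.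

**Step 8**
Reactants: 15 1-[2-hydroxy-4,6-dimethoxy-3-[(2R)-1-methylpiperidin-2-yl]phenyl]ethan-1-one; 16 methyl benzoate
Product: 18 5,7-dimethoxy-8-[(2R)-1-methylpiperidin-2-yl]-2-phenyl-4H-chromen-4-one, via 1-[2-hydroxy-4,6-dimethoxy-3-[(2R)-1-methylpiperidin-2-yl]phenyl]-3-phenylpropane-1,3-dione 17 (not isolated)
Conditions: NaH, DMF, 0 °C → rt; then conc. HCl, rt; aq. Na2CO3
Reagents that add atoms: none
Why: Crossed Claisen condensation of the phenoxide–enolate with methyl benzoate gives 1,3-diketone 17, and acid-catalysed cyclodehydration (6-exo-trig attack of the phenol on the benzoyl carbonyl, then loss of water) should close the 4-pyranone ring in a Baker–Venkataraman-type flavone synthesis.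

**Step 9**
Reactants: 18 5,7-dimethoxy-8-[(2R)-1-methylpiperidin-2-yl]-2-phenyl-4H-chromen-4-one
Product: 19 5,7-dihydroxy-8-[(2R)-1-methylpiperidin-2-yl]-2-phenyl-4H-chromen-4-one
Conditions: BBr3 (excess), CH2Cl2, −78 °C → rt; H2O quench; aq. NaHCO3
Reagents that add atoms: none
Why: Lewis-acid ether cleavage (boron coordinates each methoxy oxygen, the 5-OMe helped by chelation to C4=O, and bromide attacks methyl by SN2) should free both phenols, and the absence of heat avoids the retro-Mannich/ortho-quinone methide pathway that would racemise piperidine C2.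

**Compound list**

1 | 1,3,5-trimethoxybenzene | COc1cc(OC)cc(OC)c1 | starting material
2 | cyclopentanone | O=C1CCCC1 | starting material
3 | (2,4,6-trimethoxyphenyl)lithium | [Li]c1c(OC)cc(OC)cc1OC | intermediate (not isolated)
4 | 1-(2,4,6-trimethoxyphenyl)cyclopentan-1-ol | COc1cc(OC)c(C2(O)CCCC2)c(OC)c1 | intermediate (not isolated)
5 | 2-(cyclopent-1-en-1-yl)-1,3,5-trimethoxybenzene | COc1cc(OC)c(C2=CCCC2)c(OC)c1 | intermediate
6 | isopinocampheyl[trans-2-(2,4,6-trimethoxyphenyl)cyclopentyl]borane (Ipc from (+)-α-pinene; boron on the carbon and face of the later hydroxyl) | C[C@H]1[C@H](B[C@H]3CCC[C@@H]3c3c(OC)cc(OC)cc3OC)C[C@@H]2C[C@H]1C2(C)C | intermediate (not isolated)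
7 | (1S,2R)-2-(2,4,6-trimethoxyphenyl)cyclopentan-1-ol | O[C@H]1CCC[C@@H]1c1c(OC)cc(OC)cc1OC | intermediate
8 | (2R)-2-(2,4,6-trimethoxyphenyl)cyclopentan-1-one | O=C1CCC[C@@H]1c1c(OC)cc(OC)cc1OC | intermediate
9 | (1E,2R)-2-(2,4,6-trimethoxyphenyl)cyclopentan-1-one oxime | O/N=C1\CCC[C@@H]1c1c(OC)cc(OC)cc1OC | intermediate
10 | (2R)-2-(2,4,6-trimethoxyphenyl)-2,3,4,5-tetrahydropyridine | N1=CCCC[C@@H]1c1c(OC)cc(OC)cc1OC | intermediate (not isolated)
11 | (2R)-2-(2,4,6-trimethoxyphenyl)piperidine | N1CCCC[C@@H]1c1c(OC)cc(OC)cc1OC | intermediate
12 | (2R)-1-methylidene-2-(2,4,6-trimethoxyphenyl)piperidin-1-ium | C=[N+]1CCCC[C@@H]1c1c(OC)cc(OC)cc1OC | intermediate (not isolated)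
13 | (2R)-1-methyl-2-(2,4,6-trimethoxyphenyl)piperidine | CN1CCCC[C@@H]1c1c(OC)cc(OC)cc1OC | intermediate
14 | 1-[2,4,6-trimethoxy-3-[(2R)-1-methylpiperidin-2-yl]phenyl]ethan-1-one | CN1CCCC[C@@H]1c1c(OC)c(C(C)=O)c(OC)cc1OC | intermediate (not isolated)
15 | 1-[2-hydroxy-4,6-dimethoxy-3-[(2R)-1-methylpiperidin-2-yl]phenyl]ethan-1-one | CN1CCCC[C@@H]1c1c(O)c(C(C)=O)c(OC)cc1OC | intermediate
16 | methyl benzoate | COC(=O)c1ccccc1 | starting material
17 | 1-[2-hydroxy-4,6-dimethoxy-3-[(2R)-1-methylpiperidin-2-yl]phenyl]-3-phenylpropane-1,3-dione | CN1CCCC[C@@H]1c1c(O)c(C(=O)CC(=O)c2ccccc2)c(OC)cc1OC | intermediate (not isolated)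
18 | 5,7-dimethoxy-8-[(2R)-1-methylpiperidin-2-yl]-2-phenyl-4H-chromen-4-one | CN1CCCC[C@@H]1c1c(OC)cc(OC)c2c(=O)cc(-c3ccccc3)oc12 | intermediate
19 | 5,7-dihydroxy-8-[(2R)-1-methylpiperidin-2-yl]-2-phenyl-4H-chromen-4-one | CN1CCCC[C@@H]1c1c(O)cc(O)c2c(=O)cc(-c3ccccc3)oc12 | target

**Step count and risks**

Total step count: 9. Longest linear sequence: 9 steps (from 1 to 19).

Steps most likely to fail:

Step 5 (key step). The C1–C2 bond may break heterolytically (Beckmann fragmentation, favoured by the cation-stabilising trimethoxyphenyl group), or the C=N bond may be reduced before migration. Either process would give open-chain or non-expanded amines and could erode the configuration at C2. The fallback sets out from oxime 9 and separates rearrangement from reduction. O-Sulfonylation with TsCl and pyridine at 0 °C should give (1E,2R)-2-(2,4,6-trimethoxyphenyl)cyclopentan-1-one O-tosyl oxime F1. This is rearranged without Lewis acid or hydride by warming in aqueous THF buffered with NaHCO3 (solvolytic Beckmann rearrangement, water capturing the nitrilium) to (6R)-6-(2,4,6-trimethoxyphenyl)piperidin-2-one F2. Reduction of the lactam with LiAlH4 in THF at reflux should then give 11, where the route is rejoined.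

Step 7. Under BF3 and acetic anhydride the benzylic C2–N bond next to the very electron-rich ring may ionise, which would open the piperidine, acetylate nitrogen and racemise C2; the acylation may also stall on the BF3-complexed amine. The fallback sets out from 13 and replaces the electrophilic acylation by an anionic one. Lithiation of the ring CH between two methoxy groups (n-BuLi, TMEDA, THF, 0 °C) and quenching with N-methoxy-N-methylacetamide should give ketone 14, this time isolated. Chelation-controlled cleavage of the methoxy group beside the carbonyl and the piperidinyl group with BCl3 in CH2Cl2 at −78 to 0 °C, on the now deactivated arene, should give 15, where the route is rejoined. No compound outside the list is made.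

Step 2. The hindered, twisted aryl alkene may react slowly with the bulky borane or with poor facial selectivity, which would lower the enantiomeric purity of everything that follows. The fallback sets out from 5. Hydroboration with BH3·THF and oxidation (NaOH, H2O2) should give racemic trans-2-(2,4,6-trimethoxyphenyl)cyclopentan-1-ol F3. Lipase-catalysed kinetic resolution (Pseudomonas cepacia lipase, vinyl acetate, tert-butyl methyl ether) is expected, by analogy with trans-2-arylcycloalkanols, to acylate the (1R,2S) enantiomer to (1R,2S)-2-(2,4,6-trimethoxyphenyl)cyclopentyl acetate F4 and to leave the (1S,2R) alcohol unreacted. That alcohol is separated by chromatography and the route is rejoined at 7.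

**Further compounds**

F1 | step 5 | (1E,2R)-2-(2,4,6-trimethoxyphenyl)cyclopentan-1-one O-tosyl oxime | Cc1ccc(cc1)S(=O)(=O)O/N=C1\CCC[C@@H]1c1c(OC)cc(OC)cc1OC
F2 | step 5 | (6R)-6-(2,4,6-trimethoxyphenyl)piperidin-2-one | O=C1CCC[C@@H](N1)c1c(OC)cc(OC)cc1OC
F0 | step 7 | none | none
F3 | step 2 | racemic trans-2-(2,4,6-trimethoxyphenyl)cyclopentan-1-ol | O[C@H]1CCC[C@@H]1c1c(OC)cc(OC)cc1OC.O[C@@H]1CCC[C@H]1c1c(OC)cc(OC)cc1OC
F4 | step 2 | (1R,2S)-2-(2,4,6-trimethoxyphenyl)cyclopentyl acetate | CC(=O)O[C@@H]1CCC[C@H]1c1c(OC)cc(OC)cc1OC
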